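At 6.0 h, the question about maple was one of a small thing beside a large one.

| setting | maple | alder | flask |
|---|---|---|---|
| starting material | 1.2 M | 1.2 M | 1.2 M |
| reagent | 1.8 M | 1.8 M | 1.80 M |
| capture agent | 0.024 M | 0.012 M | 0.0240 M |
| free catalyst | 1 mM | 1 mM | 1.0 mM |
| second catalyst | 180 mM | 180 mM | 180 mM |
| remark | the very flask that is asked about, followed so far | run made earlier |  |
| time |  |  | 6.0 h |

maple run (percent of the starting material charged)

| time / min | product / % | trapped intermediate / % | starting material / % |
|---|---|---|---|
| 8.00 | 7.0 | 0.4 | 32.8 |
| 15.0 | 15.8 | 0 | 30.7 |
| 25.0 | 22.3 | 2.8 | 26.9 |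
| 40.0 | 30.5 | 1.2 | 23.4 |
| 60.0 | 40.6 | 0.9 | 19.2 |
| 120 | 62.8 | 2.7 | 13.2 |

alder run (percent of the starting material charged)

| time / h | product / % | trapped intermediate / % | starting material / % |
|---|---|---|---|
| 0.200 | 13.1 | 0 | 30.9 |
| 0.333 | 18.7 | 0.7 | 28.6 |
| 0.500 | 27.2 | 0.3 | 27.7 |
| 0.833 | 37.2 | 2.3 | 21.0 |
| 1.33 | 49.2 | 0 | 17.0 |
| 2.50 | 69.9 | 0.3 | 10.4 |

(each reading ± 1 percentage point)

- share of product in product plus trapped intermediate at 2.5 min
- share of product in product plus trapped intermediate at 30 min
- share of product in product plus trapped intermediate at 6.0 h

- steps under discussion: starting material + free catalyst <-> free catalyst + open intermediate; second catalyst + open intermediate <-> catalyst intermediate; reagent + catalyst intermediate -> second catalyst + product; open intermediate + capture agent -> trapped intermediate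

Each trapped intermediate takes up one capture agent. So in maple, trapped intermediate could not pass the capture agent charge over the starting material charge, 2.00%. I called this fraction the trap ceiling. The readings scattered by 1 percentage point, so I read no trapped amount from them. I assumed the ceiling was full at 6.0 h and reckoned the share as a correction:

share = product / (product + ceiling)

I got the product in two ways, both from the maple readings. The pool was whatever was neither product nor trapped, with the ceiling standing in for the trapped amount.

First way, pseudo-first-order, reagent held constant:

pool 57.4% at 60.0 min, 35.2% at 120 min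
decay 0.489 h⁻¹
product 93.0%, share 97.9%

Second way, reagent falling with the product. I took the rate as proportional to reagent times pool, so the logarithm of reagent over pool rises in a straight line:

reagent charge 1.50 of the starting material charge
reagent excess over pool 0.520, constant
logarithm 0.645, then 0.907
extended to 6.0 h: 1.96
product 89.4%, share 97.8%

The first way gave more product, and it cheated: it kept the reagent at its level, while the second way left 40.4% of the reagent. I kept the second. A gap of 3.6 points in product became 0.100 points in share.

For earlier times I put the full ceiling into the same fraction, which gave estimated floors. With product estimated near 25.0% at 30 min, I estimated a floor of 92.6%. With product estimated near 2.19% at 2.5 min, I estimated a floor of 52.3%.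

The forecast gave 92%, 95% and 97.8%, saying “Trapped intermediate is capped by capture agent”.

Maple gave 84.1%, 93.1% and 97.8%.

    starting material + free catalyst ⇌ free catalyst + open intermediate (K = 1.80, k = 16.0 L mol⁻¹ s⁻¹)
    second catalyst + open intermediate ⇌ catalyst intermediate (K = 0.00310 L mol⁻¹, k = 0.0230 L mol⁻¹ s⁻¹)
    reagent + catalyst intermediate → second catalyst + product (k = 0.310 L mol⁻¹ s⁻¹)
    open intermediate + capture agent → trapped intermediate (k = 0.00250 L mol⁻¹ s⁻¹)

At 6.00 h, maple held 0% of its capture agent, with trapped intermediate at 2.00% and product at 88.4%. That product and the ceiling give 97.8%.

The neighbour charged with 0.060 M of capture agent has a ceiling of 5.00%, so maple's product gives 94.6%. Computed, that neighbour gave 94.5%, with trapped intermediate at 5.00%.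

(Readings and results come from a simulation with constants of no real substance; the scatter is artificial.)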